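Ring A of the target is read as a masked 4-methylphenol: C10, the methyl-bearing ring-fusion carbon, sits para to C3 and next to C5. Oxidising such a phenol makes C10 electrophilic, and C9 of a Z-allylsilane tethered through C5–C6–C7–C8 then bonds to it. In one operation this forges C9–C10, closes ring B, creates the C10 quaternary and C9 tertiary centres under control of the C7 silyloxy carbinol, and unveils the C8=C17 methylidene. The precursor is a 2-homoprenyl-4-methylphenol carrying at C5 a CH2–CH(OTIPS)–C(CH2SiMe3)=CH–CH2CH2OTBS chain; the resulting dienone is reduced, methylated at C4, deoxygenated at C3 and extended to the E-enoic acid.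

Key step: step 12

Remark on locants: target numbering is used throughout. C1–C10 are the decalin carbons (C10 = CH3-bearing ring-fusion carbon, C5 = ring-fusion CH, C4 = quaternary carbon with CH3 and homoprenyl, C3 = the carbon that is the phenol carbon before step 12). C7 is the carbinol, C8 the methylidene carbon (=C17H2), C9 carries the chain C11–C15 (C15 = CO2H). α/β refer to the usual drawing with the C10 methyl β.

Remark on stereochemistry: a (7R) carbinol and a Z-allylsilane are the elements that map onto 7α-O, 9α-H and 10β-CH3 through a chair with the silyloxy group axial.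

Remark on protecting groups: C7–O carries TIPS (bulky, robust) and C12–O a primary TBS ether, so that C12–O can be released first; the phenol is masked as a diethylcarbamate, which is removed by hydride and so never exposes the allylsilane to acid.

Assumption: tert-butyl(but-3-yn-1-yloxy)dimethylsilane 12, the TBS ether of but-3-yn-1-ol, is bought.

Step 1
Reactants: 1 3-bromo-4-methylphenol
Product: 2 3-bromo-4-methylphenyl N,N-diethylcarbamate
Conditions: Et2NCOCl, K2CO3, MeCN, 80 °C
Reagents that add atoms: N,N-diethylcarbamoyl chloride, CCN(CC)C(=O)Cl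
Why: O-carbamoylation of the phenol gives a group that directs the next metalation and should survive the organolithium, Grignard and oxidation steps that follow.

Step 2
Reactants: 2 3-bromo-4-methylphenyl N,N-diethylcarbamate
Product: 4 3-bromo-2-iodo-4-methylphenyl N,N-diethylcarbamate, via aryllithium 3 (not isolated)
Conditions: LDA, THF, −78 °C; then I2, −78 °C → rt
Reagents that add atoms: iodine, II
Why: Directed ortho-metalation, in which the amide base (no Br/Li exchange) removes the ring proton flanked by the carbamate oxygen and bromine, and iodine then marks that carbon, the future C4.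

Step 3
Reactants: 4 3-bromo-2-iodo-4-methylphenyl N,N-diethylcarbamate; 5 5-bromo-2-methylpent-2-ene
Product: 7 3-bromo-4-methyl-2-(4-methylpent-3-en-1-yl)phenyl N,N-diethylcarbamate, via homoprenylzinc bromide 6 (not isolated)
Conditions: 5, Zn dust, I2 (cat.), DMA, 70 °C; then 4, PdCl2(dppf) (5 mol %), THF/DMA, 40 °C
Reagents that add atoms: none
Why: Negishi sp3–sp2 coupling, in which oxidative addition into C–I is much faster than into the neighbouring C–Br bond, so the homoprenyl group should enter at C4 and the bromide is kept for step 4.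

Step 4
Reactants: 7 3-bromo-4-methyl-2-(4-methylpent-3-en-1-yl)phenyl N,N-diethylcarbamate; 8 oxirane
Product: 10 3-(2-hydroxyethyl)-4-methyl-2-(4-methylpent-3-en-1-yl)phenyl N,N-diethylcarbamate, via aryllithium 9 (not isolated)
Conditions: t-BuLi (2 equiv), THF, −78 °C; then oxirane, BF3·OEt2, −78 °C
Reagents that add atoms: none
Why: Bromine–lithium exchange followed by BF3-assisted epoxide opening attaches the C6–C7 unit at −78 °C, where the carbamate is not attacked.

Step 5
Reactants: 10 3-(2-hydroxyethyl)-4-methyl-2-(4-methylpent-3-en-1-yl)phenyl N,N-diethylcarbamate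
Product: 11 4-methyl-2-(4-methylpent-3-en-1-yl)-3-(2-oxoethyl)phenyl N,N-diethylcarbamate
Conditions: Dess–Martin periodinane, CH2Cl2, 0 °C → rt
Reagents that add atoms: none
Why: Dess–Martin oxidation stops at the enolisable arylacetaldehyde under non-basic conditions, and the aldehyde is used at once.

Step 6
Reactants: 11 4-methyl-2-(4-methylpent-3-en-1-yl)-3-(2-oxoethyl)phenyl N,N-diethylcarbamate; 12 tert-butyl(but-3-yn-1-yloxy)dimethylsilane
Product: 14 3-[6-(tert-butyldimethylsilyloxy)-2-hydroxyhex-3-yn-1-yl]-4-methyl-2-(4-methylpent-3-en-1-yl)phenyl N,N-diethylcarbamate (racemic at C7), via lithium acetylide 13 (not isolated)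
Conditions: 12, n-BuLi, THF, −78 °C; then 11, −78 °C; aq. NH4Cl
Reagents that add atoms: none
Why: 1,2-Addition of a lithium acetylide to the aldehyde at low temperature joins C7 to C8; the carbinol is made as a racemate because its configuration is set in step 8.

Step 7
Reactants: 14 racemic propargylic alcohol
Product: 15 3-[6-(tert-butyldimethylsilyloxy)-2-oxohex-3-yn-1-yl]-4-methyl-2-(4-methylpent-3-en-1-yl)phenyl N,N-diethylcarbamate
Conditions: Dess–Martin periodinane, CH2Cl2, 0 °C
Reagents that add atoms: none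
Why: Dess–Martin oxidation of the propargylic alcohol gives the alkynyl ketone without base, so the acidic benzylic CH2 next to the carbonyl is not isomerised.

Step 8
Reactants: 15 alkynyl ketone
Product: 16 3-[(2R)-6-(tert-butyldimethylsilyloxy)-2-hydroxyhex-3-yn-1-yl]-4-methyl-2-(4-methylpent-3-en-1-yl)phenyl N,N-diethylcarbamate
Conditions: Ru[(R,R)-TsDPEN](p-cymene) (2 mol %), i-PrOH, 25 °C
Reagents that add atoms: none
Why: Noyori asymmetric transfer hydrogenation of an alkynyl ketone, in which the alkynyl group takes the place of the aryl group in the six-membered hydride-transfer model, so the (R,R)-catalyst should give the (R)-carbinol at C7.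

Step 9
Reactants: 16 (R)-propargylic alcohol; 17 (trimethylsilyl)methylmagnesium chloride
Product: 19 3-[(2R,3Z)-6-(tert-butyldimethylsilyloxy)-2-hydroxy-3-(trimethylsilylmethyl)hex-3-en-1-yl]-4-methyl-2-(4-methylpent-3-en-1-yl)phenyl N,N-diethylcarbamate, via alkenylmagnesium chelate 18 (not isolated)
Conditions: 17 (4 equiv), CuI (20 mol %), THF, 0 → 40 °C; aq. NH4Cl
Reagents that add atoms: none
Why: Copper-catalysed anti-carbomagnesiation of a propargylic alkoxide (Duboudin–Jousseaume type): the alkoxide holds magnesium on C9 in a five-membered chelate, CH2SiMe3 is delivered to C8 trans to it, and protonolysis leaves C11 cis to CH2SiMe3, that is the Z-allylsilane.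

Step 10
Reactants: 19 (R,Z)-allylsilane alcohol
Product: 20 3-[(2R,3Z)-6-(tert-butyldimethylsilyloxy)-2-(triisopropylsilyloxy)-3-(trimethylsilylmethyl)hex-3-en-1-yl]-4-methyl-2-(4-methylpent-3-en-1-yl)phenyl N,N-diethylcarbamate
Conditions: TIPSOTf, 2,6-lutidine, CH2Cl2, −78 → 0 °C
Reagents that add atoms: triisopropylsilyl trifluoromethanesulfonate, CC(C)[Si](OS(=O)(=O)C(F)(F)F)(C(C)C)C(C)C
Why: Silylation of the secondary allylic alcohol with a silyl triflate and a hindered base, buffered throughout so that the allylsilane is not protodesilylated.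

Step 11
Reactants: 20 carbamate-protected TIPS ether
Product: 21 3-[(2R,3Z)-6-(tert-butyldimethylsilyloxy)-2-(triisopropylsilyloxy)-3-(trimethylsilylmethyl)hex-3-en-1-yl]-4-methyl-2-(4-methylpent-3-en-1-yl)phenol
Conditions: LiAlH4, THF, 0 → 40 °C; H2O/NaOH work-up
Reagents that add atoms: none
Why: Hydride reduction of the aryl carbamate expels the phenoxide, while silyl ethers, the allylsilane and the isolated alkenes are inert to LiAlH4.

Step 12
Reactants: 21 phenol with the Z-allylsilane tether
Product: 23 bicyclic 1,4-dien-3-one with ring B closed: 4-(4-methylpent-3-en-1-yl), 10β-methyl, 8-methylidene, 7α-triisopropylsilyloxy, 9β-[2-(tert-butyldimethylsilyloxy)ethyl] (9α-H), via aryloxy-λ3-iodane 22 (not isolated)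
Conditions: PhI(OAc)2 (1.1 equiv), HFIP/CH2Cl2 (1:1), −20 °C
Reagents that add atoms: none
Why: PhI(OAc)2 exchanges an acetate for the phenol oxygen, and iodane 22 collapses in HFIP to a phenoxonium-type cation that is captured at the methyl-bearing para carbon C10 by C9, the γ-carbon of the allylsilane; the β-silyl cation at C8 then loses Me3Si to acetate and leaves C8=C17. The closest known reaction type is the hypervalent-iodine oxidative dearomatisation of 4-alkylphenols with allylsilane capture at the para carbon (oxidative Hosomi–Sakurai allylation and its spirocyclising intramolecular form). Ring B closes through a six-membered chair, 6-endo-trig with respect to the C8=C9 bond (anti SE2′, silicon opposite the incoming carbon), and the quaternary C10 cannot rearomatise. C10 is set by the arene face that this chair offers when the C7 triisopropylsilyloxy group is axial, which keeps the bulky ether out of the plane of the neighbouring CH2SiMe3 group (allylic 1,2-strain); C9 is set by the Z geometry, which puts C11 equatorial and H axial, so that C11 ends cis to the C10 methyl. The step needs closure at the para carbon C10 and not at the ortho carbon C4, both six-membered: C10 carries the larger share of the positive charge, leads to the cross-conjugated dienone and bears only a methyl group, whereas C4 bears the homoprenyl chain.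

Step 13
Reactants: 23 bicyclic 1,4-dien-3-one
Product: 24 4-en-3-one (C1–C2 saturated; other groups as in 23)
Conditions: [(Ph3P)CuH]6 (0.25 equiv), H2O (5 equiv), THF, rt
Reagents that add atoms: none
Why: Conjugate reduction with Stryker's reagent delivers hydride to the unsubstituted β-carbon C1 of the disubstituted enone arm and should leave the tetrasubstituted C4=C5 arm and the isolated alkenes untouched.

Step 14
Reactants: 24 4-en-3-one
Product: 26 trans-fused 3-ketone: 4α-methyl, 4β-(4-methylpent-3-en-1-yl), 5α-H (other groups as in 23), via lithium enolate 25 (not isolated)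
Conditions: Li (2.5 equiv), t-BuOH (1 equiv), NH3(l)/THF, −78 °C; isoprene; then MeI, −78 → −33 °C; NH4Cl
Reagents that add atoms: iodomethane, CI
Why: Stork reductive alkylation: Li/NH3 reduces the enone with axial protonation at C5 on the α-face to give the trans-fused, regiodefined C3–C4 enolate, which MeI should attack at C4 from the α-face because the β-face is shielded by the 1,3-diaxial C10 methyl group, leaving the homoprenyl group β.

Step 15
Reactants: 26 3-ketone
Product: 28 3-deoxo compound (C3 = CH2; 7α-OTIPS, C12–OTBS retained), via N-silyl hydrazone 27 (not isolated)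
Conditions: TBSNHNHTBS, Sc(OTf)3 (1 mol %), CHCl3, 60 °C; then KOt-Bu, t-BuOH, DMSO, 25 → 60 °C
Reagents that add atoms: none
Why: Wolff–Kishner reduction through the N-silyl hydrazone (Myers variant) removes the C3 carbonyl by an anionic pathway, so no C3 radical that could close onto the homoprenyl alkene is formed and the silyl ethers should survive.

Step 16
Reactants: 28 bis-silyl ether
Product: 29 primary alcohol at C12 (7α-OTIPS retained)
Conditions: HF·pyridine, pyridine, THF, 0 °C
Reagents that add atoms: none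
Why: Selective desilylation with buffered HF·pyridine, in which the unhindered primary TBS ether is cleaved far faster than the hindered secondary TIPS ether.

Step 17
Reactants: 29 primary alcohol
Product: 30 primary iodide at C12
Conditions: I2, PPh3, imidazole, CH2Cl2, 0 °C
Reagents that add atoms: iodine, II
Why: Appel-type iodination converts the primary alcohol into the iodide by SN2 displacement of the alkoxyphosphonium ion, without touching the alkenes or the silyl ether.

Step 18
Reactants: 31 ethyl acetoacetate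
Product: 32 ethyl (2E)-3-{[(trifluoromethyl)sulfonyl]oxy}but-2-enoate
Conditions: Tf2O, aq. Me4NOH, hexanes, 5 °C
Reagents that add atoms: trifluoromethanesulfonic anhydride, O=S(=O)(OS(=O)(=O)C(F)(F)F)C(F)(F)F
Why: O-Triflation of the non-chelated ammonium enolate of the β-keto ester should give the (E)-enol triflate, with the triflate trans to the ester.

Step 19
Reactants: 30 primary iodide; 32 ethyl (2E)-3-{[(trifluoromethyl)sulfonyl]oxy}but-2-enoate
Product: 34 ethyl (2E)-enoate with 7α-OTIPS (full side chain C11–C15 in place), via alkylzinc iodide 33 (not isolated)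
Conditions: Zn dust, LiCl, THF, 40 °C; then 32, Pd(PPh3)4 (5 mol %), THF, 25 → 45 °C
Reagents that add atoms: none
Why: Zinc insertion into the primary iodide and Negishi coupling with the enol triflate, which proceeds with retention of alkene geometry and should therefore give the E-enoate (C12 trans to the ester).

Step 20
Reactants: 34 ethyl (2E)-enoate with 7α-OTIPS
Product: 36 CNP0169778.1, (2E)-5-[7α-hydroxy-4α,10β-dimethyl-8-methylidene-4β-(4-methylpent-3-en-1-yl)-5α,9α-H-decalin-9-yl]-3-methylpent-2-enoic acid, via hydroxy ester 35 (not isolated)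
Conditions: TBAF, THF, 60 °C; then LiOH, MeOH/H2O, 40 °C; aq. HCl to pH 3
Reagents that add atoms: lithium hydroxide, [Li+].[OH-]
Why: Fluoride cleaves the C7 TIPS ether and hydroxide saponifies the ethyl ester (ester hydrolysis), neither operation touching a stereocentre or an alkene.

Compound list

1 | 3-bromo-4-methylphenol | Cc1ccc(O)cc1Br | starting material
2 | 3-bromo-4-methylphenyl N,N-diethylcarbamate | CCN(CC)C(=O)Oc1ccc(C)c(Br)c1 | intermediate
3 | 3-bromo-2-lithio-4-methylphenyl N,N-diethylcarbamate | CCN(CC)C(=O)Oc1ccc(C)c(Br)c1[Li] | intermediate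
4 | 3-bromo-2-iodo-4-methylphenyl N,N-diethylcarbamate | CCN(CC)C(=O)Oc1ccc(C)c(Br)c1I | intermediate
5 | 5-bromo-2-methylpent-2-ene | CC(C)=CCCBr | starting material
6 | (4-methylpent-3-en-1-yl)zinc bromide | CC(C)=CCC[Zn]Br | intermediate
7 | 3-bromo-4-methyl-2-(4-methylpent-3-en-1-yl)phenyl N,N-diethylcarbamate | CCN(CC)C(=O)Oc1ccc(C)c(Br)c1CCC=C(C)C | intermediate
8 | oxirane | C1CO1 | starting material
9 | 3-lithio-4-methyl-2-(4-methylpent-3-en-1-yl)phenyl N,N-diethylcarbamate | CCN(CC)C(=O)Oc1ccc(C)c([Li])c1CCC=C(C)C | intermediate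
10 | 3-(2-hydroxyethyl)-4-methyl-2-(4-methylpent-3-en-1-yl)phenyl N,N-diethylcarbamate | CCN(CC)C(=O)Oc1ccc(C)c(CCO)c1CCC=C(C)C | intermediate
11 | 4-methyl-2-(4-methylpent-3-en-1-yl)-3-(2-oxoethyl)phenyl N,N-diethylcarbamate | CCN(CC)C(=O)Oc1ccc(C)c(CC=O)c1CCC=C(C)C | intermediate
12 | tert-butyl(but-3-yn-1-yloxy)dimethylsilane | C#CCCO[Si](C)(C)C(C)(C)C | starting material
13 | lithium 4-(tert-butyldimethylsilyloxy)but-1-yn-1-ide | [Li]C#CCCO[Si](C)(C)C(C)(C)C | intermediate
14 | racemic propargylic alcohol (C7–OH, C8≡C9) | CCN(CC)C(=O)Oc1ccc(C)c(CC(O)C#CCCO[Si](C)(C)C(C)(C)C)c1CCC=C(C)C | intermediate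
15 | alkynyl ketone (C7=O) | CCN(CC)C(=O)Oc1ccc(C)c(CC(=O)C#CCCO[Si](C)(C)C(C)(C)C)c1CCC=C(C)C | intermediate
16 | (R)-propargylic alcohol | CCN(CC)C(=O)Oc1ccc(C)c(C[C@@H](O)C#CCCO[Si](C)(C)C(C)(C)C)c1CCC=C(C)C | intermediate
17 | (trimethylsilyl)methylmagnesium chloride | C[Si](C)(C)C[Mg]Cl | starting material
18 | alkenylmagnesium chelate (O–Mg–C9 five-membered ring, CH2SiMe3 on C8) | CCN(CC)C(=O)Oc1ccc(C)c(C[C@H]2O[Mg]C(CCO[Si](C)(C)C(C)(C)C)=C2C[Si](C)(C)C)c1CCC=C(C)C | intermediate
19 | (2R,3Z)-allylsilane alcohol | CCN(CC)C(=O)Oc1ccc(C)c(C[C@@H](O)/C(C[Si](C)(C)C)=C/CCO[Si](C)(C)C(C)(C)C)c1CCC=C(C)C | intermediate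
20 | (2R,3Z)-allylsilane TIPS ether, aryl carbamate | CCN(CC)C(=O)Oc1ccc(C)c(C[C@@H](O[Si](C(C)C)(C(C)C)C(C)C)/C(C[Si](C)(C)C)=C/CCO[Si](C)(C)C(C)(C)C)c1CCC=C(C)C | intermediate
21 | key-step precursor: 2-homoprenyl-4-methylphenol with the (2R,3Z) allylsilane chain | Cc1ccc(O)c(CCC=C(C)C)c1C[C@@H](O[Si](C(C)C)(C(C)C)C(C)C)/C(C[Si](C)(C)C)=C/CCO[Si](C)(C)C(C)(C)C | intermediate
22 | aryloxy(phenyl)-λ3-iodanyl acetate of 21 | CC(=O)OI(c1ccccc1)Oc1ccc(C)c(C[C@@H](O[Si](C(C)C)(C(C)C)C(C)C)/C(C[Si](C)(C)C)=C/CCO[Si](C)(C)C(C)(C)C)c1CCC=C(C)C | intermediate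
23 | bicyclic 1,4-dien-3-one (7α-OTIPS, 8-methylidene, 9α-H, 10β-CH3) | C=C1[C@H](O[Si](C(C)C)(C(C)C)C(C)C)CC2=C(CCC=C(C)C)C(=O)C=C[C@]2(C)[C@H]1CCO[Si](C)(C)C(C)(C)C | intermediate
24 | 4-en-3-one | C=C1[C@H](O[Si](C(C)C)(C(C)C)C(C)C)CC2=C(CCC=C(C)C)C(=O)CC[C@]2(C)[C@H]1CCO[Si](C)(C)C(C)(C)C | intermediate
25 | lithium C3–C4 enolate (5α-H) | C=C1[C@H](O[Si](C(C)C)(C(C)C)C(C)C)C[C@H]2C(CCC=C(C)C)=C(O[Li])CC[C@]2(C)[C@H]1CCO[Si](C)(C)C(C)(C)C | intermediate
26 | 3-ketone (4α-CH3, 4β-homoprenyl, 5α-H) | C=C1[C@H](O[Si](C(C)C)(C(C)C)C(C)C)C[C@H]2[C@@](C)(CCC=C(C)C)C(=O)CC[C@]2(C)[C@H]1CCO[Si](C)(C)C(C)(C)C | intermediate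
27 | N-(tert-butyldimethylsilyl)hydrazone of 26 | C=C1[C@H](O[Si](C(C)C)(C(C)C)C(C)C)C[C@H]2[C@@](C)(CCC=C(C)C)C(=NN[Si](C)(C)C(C)(C)C)CC[C@]2(C)[C@H]1CCO[Si](C)(C)C(C)(C)C | intermediate
28 | 3-deoxo bis-silyl ether | C=C1[C@H](O[Si](C(C)C)(C(C)C)C(C)C)C[C@H]2[C@@](C)(CCC=C(C)C)CCC[C@]2(C)[C@H]1CCO[Si](C)(C)C(C)(C)C | intermediate
29 | C12 primary alcohol | C=C1[C@H](O[Si](C(C)C)(C(C)C)C(C)C)C[C@H]2[C@@](C)(CCC=C(C)C)CCC[C@]2(C)[C@H]1CCO | intermediate
30 | C12 primary iodide | C=C1[C@H](O[Si](C(C)C)(C(C)C)C(C)C)C[C@H]2[C@@](C)(CCC=C(C)C)CCC[C@]2(C)[C@H]1CCI | intermediate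
31 | ethyl acetoacetate | CCOC(=O)CC(C)=O | starting material
32 | ethyl (2E)-3-{[(trifluoromethyl)sulfonyl]oxy}but-2-enoate | C/C(OS(=O)(=O)C(F)(F)F)=C\C(=O)OCC | intermediate
33 | alkylzinc iodide from 30 | C=C1[C@H](O[Si](C(C)C)(C(C)C)C(C)C)C[C@H]2[C@@](C)(CCC=C(C)C)CCC[C@]2(C)[C@H]1CC[Zn]I | intermediate
34 | ethyl (2E)-enoate, 7α-OTIPS | C=C1[C@H](O[Si](C(C)C)(C(C)C)C(C)C)C[C@H]2[C@@](C)(CCC=C(C)C)CCC[C@]2(C)[C@H]1CC/C(C)=C/C(=O)OCC | intermediate
35 | ethyl (2E)-enoate, 7α-OH | C=C1[C@H](O)C[C@H]2[C@@](C)(CCC=C(C)C)CCC[C@]2(C)[C@H]1CC/C(C)=C/C(=O)OCC | intermediate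
36 | CNP0169778.1 | C=C1[C@H](O)C[C@H]2[C@@](C)(CCC=C(C)C)CCC[C@]2(C)[C@H]1CC/C(C)=C/C(=O)O | target

Total step count: 20. Longest linear sequence: 19 steps (steps 1–17, 19 and 20, from 1 to 36); step 18 is a one-step side branch.

Steps most likely to fail

Step 12. The ring closure may lose facial control if the chair with the C7 silyloxy group equatorial competes or prevails; C9 would then bond to the opposite arene face and C9/C10 would come out with the unnatural configuration relative to C7. Closure at the ortho carbon C4 is a second, smaller leak. The fallback turns the stereochemical relay round: the cyclisation is run in the C7-epimeric series and C7 is inverted afterwards. It sets out from ynone 15. Transfer hydrogenation with the (S,S)-catalyst should give (S)-propargylic alcohol F1, carbomagnesiation with 17/CuI (S,Z)-allylsilane alcohol F2, Et3SiOTf/2,6-lutidine triethylsilyl ether F3, and LiAlH4 (7S)-phenol F4. PhI(OAc)2 in HFIP should then deliver, through the equatorial-silyloxy chair, 7β-triethylsilyloxy dienone F5 with C9 and C10 as in 23. PPTS in MeOH should release 7β-hydroxy dienone F6 with the primary TBS ether kept. A Mitsunobu reaction (4-nitrobenzoic acid, PPh3, DIAD) inverts C7 to 7α-nitrobenzoate F7; the equatorial leaving group has no antiperiplanar hydrogen, so substitution should outrun elimination. K2CO3/MeOH then gives 7α-hydroxy dienone F8, and TIPSOTf/2,6-lutidine brings the sequence back to dienone 23.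

Step 14. Proton exchange between the enolate, amide base and product in ammonia may cause over-methylation at C2, O-methylation or simple protonation at C4, and face selectivity at C4 may erode as the mixture warms. The fallback separates the reduction from the C–C bond formation. It sets out from enone 24: Li/NH3 reduction followed by a Me3SiCl/Et3N quench should give trimethylsilyl enol ether F9, which is isolated. MeLi in THF regenerates the amine-free lithium enolate 25, and MeI in THF/DMPU at −78 °C returns to ketone 26.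

Step 15. The strongly basic medium may move the exocyclic C8=C17 double bond into the ring, and hydrazone formation next to the quaternary C4 may stall. The fallback replaces the anionic deoxygenation by a radical one with a fast hydrogen donor. It sets out from ketone 26: NaBH4 should give 3β-alcohol F10 and NaH/CS2/MeI S-methyl xanthate F11. Bu3SnH/AIBN with catalytic PhSeSePh then leads back to 28; benzeneselenol formed in situ should trap the C3 radical before it can close 5-exo onto the homoprenyl alkene.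

Further compounds

F1 | step 12 | (S)-propargylic alcohol | CCN(CC)C(=O)Oc1ccc(C)c(C[C@H](O)C#CCCO[Si](C)(C)C(C)(C)C)c1CCC=C(C)C
F2 | step 12 | (S,Z)-allylsilane alcohol | CCN(CC)C(=O)Oc1ccc(C)c(C[C@H](O)/C(C[Si](C)(C)C)=C/CCO[Si](C)(C)C(C)(C)C)c1CCC=C(C)C
F3 | step 12 | triethylsilyl ether | CCN(CC)C(=O)Oc1ccc(C)c(C[C@H](O[Si](CC)(CC)CC)/C(C[Si](C)(C)C)=C/CCO[Si](C)(C)C(C)(C)C)c1CCC=C(C)C
F4 | step 12 | (7S)-phenol | Cc1ccc(O)c(CCC=C(C)C)c1C[C@H](O[Si](CC)(CC)CC)/C(C[Si](C)(C)C)=C/CCO[Si](C)(C)C(C)(C)C
F5 | step 12 | 7β-triethylsilyloxy dienone | C=C1[C@@H](O[Si](CC)(CC)CC)CC2=C(CCC=C(C)C)C(=O)C=C[C@]2(C)[C@H]1CCO[Si](C)(C)C(C)(C)C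
F6 | step 12 | 7β-hydroxy dienone | C=C1[C@@H](O)CC2=C(CCC=C(C)C)C(=O)C=C[C@]2(C)[C@H]1CCO[Si](C)(C)C(C)(C)C
F7 | step 12 | 7α-nitrobenzoate | C=C1[C@H](OC(=O)c3ccc(cc3)[N+](=O)[O-])CC2=C(CCC=C(C)C)C(=O)C=C[C@]2(C)[C@H]1CCO[Si](C)(C)C(C)(C)C
F8 | step 12 | 7α-hydroxy dienone | C=C1[C@H](O)CC2=C(CCC=C(C)C)C(=O)C=C[C@]2(C)[C@H]1CCO[Si](C)(C)C(C)(C)C
F9 | step 14 | trimethylsilyl enol ether | C=C1[C@H](O[Si](C(C)C)(C(C)C)C(C)C)C[C@H]2C(CCC=C(C)C)=C(O[Si](C)(C)C)CC[C@]2(C)[C@H]1CCO[Si](C)(C)C(C)(C)C
F10 | step 15 | 3β-alcohol | C=C1[C@H](O[Si](C(C)C)(C(C)C)C(C)C)C[C@H]2[C@@](C)(CCC=C(C)C)[C@@H](O)CC[C@]2(C)[C@H]1CCO[Si](C)(C)C(C)(C)C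
F11 | step 15 | S-methyl xanthate | C=C1[C@H](O[Si](C(C)C)(C(C)C)C(C)C)C[C@H]2[C@@](C)(CCC=C(C)C)[C@@H](OC(=S)SC)CC[C@]2(C)[C@H]1CCO[Si](C)(C)C(C)(C)C
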